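**Retrosynthetic overview**
1. Target 15 ⇒ C3 acetylation and Mitsunobu C11–O bond ⇒ diol 12 + umbelliferone 13 (coumarin attached last).
2. 12 ⇒ conjugated ester 10, by deconjugative kinetic protonation (gives exocyclic C8=C12 and C9–H) and ester reduction.
3. 10 ⇒ alkylidene β-keto ester 8, by methyl-cuprate addition at C10 (third contiguous quaternary carbon, cis fusion) and OTf→CH3 exchange at C8.
4. 8 ⇒ dienone 6 ⇒ epoxy-salicylate 5: ring A and the C4–C5 quaternary–quaternary bond form in one dearomatising epoxide→para-ipso cyclisation; C3 is then corrected by oxidation/Selectride.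
5. 5 ⇒ methyl 2,3-dimethylbenzoate 1 (C–H hydroxylation, lateral prenylation, Shi epoxidation). Ring order: B (the benzene ring of 1) → A (key step) → coumarin appended.

Assumption and numbering: the SMILES is taken as definitive (methyl on both ring-fusion carbons, cis-fused, C27H34O5; 3β-OAc, 5β-Me, 9β-CH2OAr, 10β-Me = 3S,5S,9S,10R). Drimane-type numbering is used: C1–C10 decalin, C11 = CH2O on C9, C12 = exocyclic CH2 on C8, β = face of the two angular methyls.

**Step 1**
Reactants: 1, methyl 2,3-dimethylbenzoate
Product: 2, methyl 6-hydroxy-2,3-dimethylbenzoate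
Conditions: [RuCl2(p-cymene)]2 (2.5 mol%), K2S2O8, TFA/TFAA, 80 °C; aq. NaHCO3 work-up
Reagents that add atoms: trifluoroacetic acid, OC(=O)C(F)(F)F (oxygen source; the aryl trifluoroacetate is hydrolysed on work-up)
Why: Ester-directed Ru(II)-catalysed ortho C–H oxygenation; C6–H is the only ortho C–H, so the regiochemistry is unambiguous.

**Step 2**
Reactants: 2, methyl 6-hydroxy-2,3-dimethylbenzoate; 3, prenyl bromide
Product: 4, methyl 6-hydroxy-3-methyl-2-(4-methylpent-3-en-1-yl)benzoate
Conditions: LDA (2.3 equiv), THF, −78 °C; then 3, −78 → 0 °C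
Reagents that add atoms: prenyl bromide, CC(C)=CCBr
Why: Lateral (benzylic) lithiation of an o-toluate: after phenoxide formation only the methyl ortho to the ester gives the ester-stabilised benzylic anion, which is C-alkylated by SN2 on the allylic bromide.

**Step 3**
Reactants: 4, methyl 6-hydroxy-3-methyl-2-(4-methylpent-3-en-1-yl)benzoate
Product: 5, methyl 2-{2-[(2R)-3,3-dimethyloxiran-2-yl]ethyl}-6-hydroxy-3-methylbenzoate
Conditions: Shi ketone (D-fructose-derived, 30 mol%), Oxone, K2CO3, Bu4NHSO4, MeCN/DMM/aq. buffer (pH ≈ 10.5), 0 °C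
Reagents that add atoms: Oxone (potassium peroxymonosulfate), [K+].[O-]S(=O)(=O)OO
Why: Shi asymmetric epoxidation (dioxirane, spiro transition state) of the electron-rich trisubstituted olefin gives the (R)-epoxide; the H-bonded, ester-deactivated phenol reacts far more slowly than the alkene.

**Step 4 (key step)**
Reactants: 5, the (R)-epoxy salicylate
Product: 6, methyl (4aS,6R)-6-hydroxy-4a,5,5-trimethyl-2-oxo-2,4a,5,6,7,8-hexahydronaphthalene-1-carboxylate (3α-OH, 5β-Me, 4,4-Me2, 8-oxo, Δ6 and Δ9(10), 9-CO2Me)
Conditions: MeAlCl2 (2.2 equiv), CH2Cl2, −78 → −40 °C; cold quench (Et3N/MeOH, then Rochelle salt)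
Reagents that add atoms: none
Why: Proposed new method: MeAlCl2 converts the phenol into an aluminium salicylate and activates the epoxide at its tertiary carbon, and the para carbon of the phenoxide (C5, ipso to CH3) attacks C4 anti to the C–O bond through a six-membered chair-like transition state; the only other reachable ring carbon (C9) is ipso to the ester and deactivated, and because C5 bears no H the adduct collapses to the 4,4-disubstituted cyclohexa-2,5-dienone, creating the C4/C5 quaternary pair and fixing C5 by chirality transfer from the epoxide (3-O equatorial, 5-CH3 axial, i.e. trans); the closest known chemistry is MeAlCl2-promoted epoxide-initiated cation–arene (polyene-type) cyclisation and ipso-Friedel–Crafts dearomatisation of para-substituted phenols.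

**Step 5**
Reactants: 6, dienone alcohol
Product: 7, methyl (4aS)-4a,5,5-trimethyl-2,6-dioxo-2,4a,5,6,7,8-hexahydronaphthalene-1-carboxylate (3-ketone)
Conditions: Dess–Martin periodinane, NaHCO3, CH2Cl2, 0 °C → rt
Reagents that add atoms: none
Why: Dess–Martin oxidation of the secondary alcohol; the cyclisation necessarily gives 3-OH trans to 5-Me whereas the target needs cis, so C3 is taken to the ketone once the epoxide stereocentre has fixed C5.

**Step 6**
Reactants: 7, dienone ketone
Product: 8, methyl (4aS,6S)-6-hydroxy-4a,5,5-trimethyl-2-oxo-2,3,4,4a,5,6,7,8-octahydronaphthalene-1-carboxylate (3β-OH, 5β-Me, 8-oxo, Δ9(10))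
Conditions: K-Selectride (2.5 equiv), THF, −78 → −20 °C; aq. NH4Cl
Reagents that add atoms: none
Why: Trialkylborohydride conjugate reduction of the β-unsubstituted enone arm (C6=C7; the tetrasubstituted C9=C10 arm is inert) masks C8 as its dienolate, and a second hydride reduces the C3 ketone from the equatorial α side, anti to the syn-axial 5β-methyl of the rigid ring-A chair (C10 still sp2), giving the axial 3β-alcohol as in Selectride reductions of 3,3,5-trimethylcyclohexanone.

**Step 7**
Reactants: 8, alkylidene β-keto ester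
Product: 9, methyl (4aS,6S,8aS)-6-hydroxy-4a,5,5,8a-tetramethyl-2-[(trifluoromethanesulfonyl)oxy]-3,4,4a,5,6,7,8,8a-octahydronaphthalene-1-carboxylate (10β-Me, cis-fused; C8 enol triflate)
Conditions: Me2CuLi (3 equiv), Et2O, −40 → −10 °C; then PhNTf2 (1.3 equiv), THF, −10 °C → rt
Reagents that add atoms: lithium dimethylcuprate, [Li+].C[Cu-]C; N-phenyl-bis(trifluoromethanesulfonimide), O=S(=O)(N(c1ccccc1)S(=O)(=O)C(F)(F)F)C(F)(F)F
Why: Cuprate conjugate addition to a doubly activated alkylidene β-keto ester: methyl enters C10 anti to the bulky C4 quaternary substituent on C5 (avoiding the syn-axial 4α-methyl), i.e. syn to 5-Me, giving the cis ring fusion as in cuprate additions to 10-methyl-octalones, and the stabilised enolate is O-triflated in situ while the hindered axial C3 alkoxide is not.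

**Step 8**
Reactants: 9, enol triflate
Product: 10, methyl (4aS,6S,8aS)-6-hydroxy-2,4a,5,5,8a-pentamethyl-3,4,4a,5,6,7,8,8a-octahydronaphthalene-1-carboxylate (8-Me, Δ8(9), 9-CO2Me)
Conditions: Me2CuLi (3 equiv), THF, −20 → 0 °C
Reagents that add atoms: lithium dimethylcuprate, [Li+].C[Cu-]C
Why: Addition–elimination coupling of a β-triflyloxy enoate with a Gilman cuprate (McMurry–Scott/Weiler type) replaces OTf by CH3 without touching any stereocentre.

**Step 9**
Reactants: 10, conjugated ester
Product: 11, methyl (1S,4aS,6S,8aR)-6-hydroxy-4a,5,5,8a-tetramethyl-2-methylidenedecahydronaphthalene-1-carboxylate (9β-CO2Me, 9α-H, exocyclic C8=C12)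
Conditions: LDA (3.5 equiv), THF/HMPA, −78 → −30 °C; then 2,6-di-tert-butylphenol, −78 °C
Reagents that add atoms: none
Why: Deconjugative isomerisation by kinetic enolate protonation (β- to γ-cyclogeranate type): LDA removes a proton from the C8 methyl syn to the ester to give the exocyclic dienolate, and C9 is protonated from the α face (equatorial, opposite the syn-axial 5β-methyl in the conformer that keeps the 3β-oxygen equatorial), leaving CO2Me β and cis to 10-Me.

**Step 10**
Reactants: 11, β,γ-unsaturated ester
Product: 12, (2S,4aR,5S,8aS)-5-(hydroxymethyl)-1,1,4a,8a-tetramethyl-6-methylidenedecahydronaphthalen-2-ol (3β,11-diol)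
Conditions: LiAlH4, Et2O, 0 °C
Reagents that add atoms: none
Why: Hydride reduction of the ester to the primary alcohol, run cold so that the C9–H next to the ester is not epimerised before reduction.

**Step 11**
Reactants: 12, diol; 13, umbelliferone (7-hydroxycoumarin)
Product: 14, 7-{[(1S,4aS,6S,8aR)-6-hydroxy-4a,5,5,8a-tetramethyl-2-methylidenedecahydronaphthalen-1-yl]methoxy}-2H-chromen-2-one
Conditions: 13, PPh3, DIAD, THF, 0 °C → rt
Reagents that add atoms: none beyond reactant 13
Why: Mitsunobu etherification (SN2 at primary C11) with the acidic phenol as pronucleophile; the axial, neopentyl C3–OH does not react and no stereocentre is involved.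

**Step 12**
Reactants: 14, hydroxy ether
Product: 15, target
Conditions: Ac2O, DMAP, Et3N, CH2Cl2, rt → 40 °C
Reagents that add atoms: acetic anhydride, CC(=O)OC(C)=O
Why: DMAP-catalysed acylation of the remaining hindered secondary alcohol with retention at C3; the coumarin and exocyclic olefin are inert.

**Compound list**
1 | methyl 2,3-dimethylbenzoate | COC(=O)c1cccc(C)c1C | starting material
2 | methyl 6-hydroxy-2,3-dimethylbenzoate | COC(=O)c1c(O)ccc(C)c1C | intermediate
3 | prenyl bromide (1-bromo-3-methylbut-2-ene) | CC(C)=CCBr | starting material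
4 | methyl 6-hydroxy-3-methyl-2-(4-methylpent-3-en-1-yl)benzoate | COC(=O)c1c(O)ccc(C)c1CCC=C(C)C | intermediate
5 | methyl 2-{2-[(2R)-3,3-dimethyloxiran-2-yl]ethyl}-6-hydroxy-3-methylbenzoate | COC(=O)c1c(O)ccc(C)c1CC[C@H]1OC1(C)C | intermediate
6 | methyl (4aS,6R)-6-hydroxy-4a,5,5-trimethyl-2-oxo-2,4a,5,6,7,8-hexahydronaphthalene-1-carboxylate (3α-OH, 5β-Me dienone) | O=C1C=C[C@]2(C)C(C)(C)[C@H](O)CCC2=C1C(=O)OC | intermediate
7 | methyl (4aS)-4a,5,5-trimethyl-2,6-dioxo-2,4a,5,6,7,8-hexahydronaphthalene-1-carboxylate | O=C1C=C[C@]2(C)C(C)(C)C(=O)CCC2=C1C(=O)OC | intermediate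
8 | methyl (4aS,6S)-6-hydroxy-4a,5,5-trimethyl-2-oxo-2,3,4,4a,5,6,7,8-octahydronaphthalene-1-carboxylate (3β-OH) | O=C1CC[C@]2(C)C(C)(C)[C@@H](O)CCC2=C1C(=O)OC | intermediate
9 | methyl (4aS,6S,8aS)-6-hydroxy-4a,5,5,8a-tetramethyl-2-[(trifluoromethanesulfonyl)oxy]-3,4,4a,5,6,7,8,8a-octahydronaphthalene-1-carboxylate | FC(F)(F)S(=O)(=O)OC=1CC[C@]2(C)C(C)(C)[C@@H](O)CC[C@]2(C)C1C(=O)OC | intermediate
10 | methyl (4aS,6S,8aS)-6-hydroxy-2,4a,5,5,8a-pentamethyl-3,4,4a,5,6,7,8,8a-octahydronaphthalene-1-carboxylate | CC=1CC[C@]2(C)C(C)(C)[C@@H](O)CC[C@]2(C)C1C(=O)OC | intermediate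
11 | methyl (1S,4aS,6S,8aR)-6-hydroxy-4a,5,5,8a-tetramethyl-2-methylidenedecahydronaphthalene-1-carboxylate | C=C1CC[C@]2(C)C(C)(C)[C@@H](O)CC[C@]2(C)[C@H]1C(=O)OC | intermediate
12 | (2S,4aR,5S,8aS)-5-(hydroxymethyl)-1,1,4a,8a-tetramethyl-6-methylidenedecahydronaphthalen-2-ol | C=C1CC[C@]2(C)C(C)(C)[C@@H](O)CC[C@]2(C)[C@H]1CO | intermediate
13 | umbelliferone (7-hydroxy-2H-chromen-2-one) | Oc1ccc2ccc(=O)oc2c1 | starting material
14 | 7-{[(1S,4aS,6S,8aR)-6-hydroxy-4a,5,5,8a-tetramethyl-2-methylidenedecahydronaphthalen-1-yl]methoxy}-2H-chromen-2-one | C=C1CC[C@]2(C)C(C)(C)[C@@H](O)CC[C@]2(C)[C@H]1COc1ccc2ccc(=O)oc2c1 | intermediate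
15 | (2S,4aR,5S,8aS)-1,1,4a,8a-tetramethyl-6-methylidene-5-{[(2-oxo-2H-chromen-7-yl)oxy]methyl}decahydronaphthalen-2-yl acetate | C=C1CC[C@]2(C)C(C)(C)[C@@H](OC(C)=O)CC[C@]2(C)[C@H]1COc1ccc2ccc(=O)oc2c1 | target

**Totals**
Total step count: 12. Longest linear sequence: 12 steps (from methyl 2,3-dimethylbenzoate; prenyl bromide and umbelliferone are bought).

**Three steps most likely to fail, with fallbacks**
- **Step 4 (dearomative epoxide ipso-cyclisation).** Risks are Meinwald rearrangement of the epoxide, attack at C9, or dienone–phenol rearrangement of 6. Fallback: reverse the polarity. Oxidise the phenol (PhI(OAc)2, HFIP) in a substrate carrying the C3 ketone as its silyl enol ether, so that the tertiary enol carbon C4 attacks the phenoxenium para carbon. This gives 7 directly, but enantiocontrol would then need a chiral aryl-iodine(III) catalyst or a resolution.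
- **Step 7 (methyl cuprate addition creating C10 next to two quaternary carbons).** Fallback: transfer CH2 instead of CH3. Cyclopropanate the alkylidene β-keto ester with dimethylsulfoxonium methylide (Corey–Chaykovsky), then open the cyclopropyl β-keto ester reductively (SmI2 or Li/NH3) to reveal the C10 methyl, and triflate the resulting enolate as before.
- **Step 9 (C9 configuration by kinetic protonation in a conformationally mobile cis-decalin).** Fallback, useful if the β face rather than the α face proves accessible: set C9 by C–C bond formation instead of C–H. Remove the ester from the cuprate adduct (Krapcho), convert the C8 ketone into the 8-methyl-Δ8(9) olefin (MeLi/CeCl3, dehydration), and run a Me2AlCl/paraformaldehyde ene reaction. This installs C11 and the exocyclic methylene in one step, with carbon rather than hydrogen entering from the open face.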